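Ring atoms of the target are numbered O1, C2, C3, C4, C5; C6 is the benzylic carbon of the branch on C4. Compounds carry the numbers of the compound list (1–22).

## Analysis of the target

- Compound 22 is an oxolane substituted on every carbon: C2 carries a 4-hydroxyphenyl group, C3 a 2,4-dihydroxybenzoyl group, C4 a 4-hydroxybenzyl group (C6) and C5 a 2,4-dihydroxyphenyl group.
- The four stereocentres are contiguous, (2S,3S,4S,5R). The relationships are 2,3-trans, 3,4-trans and 4,5-cis, so the aryl groups on C2 and C5 and the benzyl group on C4 share one face and the aroyl group alone takes the other.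
- C3 is α to a ketone and trans to both neighbours, so it already sits in its more stable arrangement. The 4,5-cis pair of a benzyl group and an ortho-substituted aryl group is the crowded relationship and has to be set kinetically, together with its sense relative to C2.
- C2 and C5 are benzylic ether carbons on para- or ortho,para-oxygenated arenes and ionise readily with acid. Base can enolise C3 and expel O1 by β-elimination.
- Six free phenols and an electron-rich aryl ketone restrict the end-game to mild, non-acidic deprotection.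
- The difficulty is therefore four adjacent centres on a five-membered ring with one cis pair that thermodynamics will not supply, not the carbon skeleton.
- The strategy rests on this feature: an O–C6 bond from the ortho-hydroxyl of the C5 aryl group would close a chroman cis-fused to the oxolane across C4–C5. Read that way, C5 with its aryl group is the carbonyl carbon of a salicylaldehyde, and C4–C6 is a styrene double bond tethered to it through O1, C2 and C3.

## Retrosynthetic reasoning

**22 from 20 (O–C6 bond added).** The phenol oxygen of the C5 aryl group is joined to C6, which gives the cis-fused furochroman 20. This turns the difficult 4,5-cis relationship into a ring-fusion constraint. The added bond is the only benzylic C–O bond with a phenoxide leaving group and a para-hydroxyphenyl donor, so the forward step can cut it selectively through quinone methide 21, which takes up hydride at C6.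

**20 from 19 (phenol protection).** All five phenols of 20 are carried as benzyl ethers. These tolerate base, organolithium reagents and a Lewis acid, and they are removed by hydrogenolysis in neutral solvent, which avoids acid at the two benzylic ether carbons of the oxolane.

**19 from 15 and 18 (carbonyl–aryl bond).** The bond between the C3 carbonyl carbon and its arene is cut, leading to Weinreb amide 15 and aryllithium 18. The aryllithium comes from bromide 17, the dibenzyl ether of 16. Cutting here keeps the most electron-rich, chelating ketone out of the Lewis-acid step. It also leaves an electron-withdrawing, non-enolising amide on C3 that disfavours a cation at C2, and the amide accepts exactly one aryl group.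

**15 from 10 and 11 (key disconnection).** The bonds O1–C5, C4–C5 and O–C6 are cut together. All three radiate from one aldehyde carbon and one double bond, so the fragments are simply the secondary alcohol 10 and salicylaldehyde 11, joined in the forward sense by condensation. The forward reaction must form the oxolane and the chroman in one operation and set C4, C5 and C6 from the two centres already present in 10.

**10 from 9, and 9 from 7 and 1 (aldol bond C2–C3).** The C2–C3 bond is an aldol bond. A syn aldol, once its hydroxyl oxygen and its vinyl carbon are tied into the ring, places the aryl group on C2 and the carbonyl group on C3 trans, as in 22. An auxiliary-controlled boron aldol of imide 7 with aldehyde 1 gives 9 with both centres set, and exchange of the auxiliary for the N-methoxy-N-methylamide gives 10.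

**7 from 4 and 5, and 4 from 1 and 2.** The N-acyl bond of 7 leads to acid 4 and auxiliary 5. The E double bond of 4 is cut to aldehyde 1 and phosphonium salt 2. Aldehyde 1 therefore supplies both para-oxygenated arenes.

## Alternatives that were turned down

**Alternative 1:** cyclopropane (3+2) annulation.
- Disconnection: O1–C5 and C2–C3. This leaves the trans donor–acceptor cyclopropane A2 and 4-acetoxybenzaldehyde A3. In A2, C3 is the malonate carbon and C5 has the configuration opposite to that in 22.
- Forward key step: Sn(OTf)2 binds the diester, the aldehyde oxygen opens the ring at benzylic C5 from the back, and the malonate carbon closes on the aldehyde carbon to give oxolane diester A1.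
- For: the step is convergent, inversion at C5 is stereospecific, this type of annulation favours the 2,5-cis oxolane that 22 needs, and C4 passes through untouched. The acetates damp the arenes so that the ring-opened zwitterion is not over-stabilised.
- Against: A1 has two esters on C3 where 22 has one aryl ketone and a hydrogen. One ester has to be removed and the other converted into the ketone, which costs at least five further steps. The acetates would not survive the organometallic reagent needed for the ketone. A2 is a trisubstituted cyclopropane with two stereocentres that needs its own enantioselective synthesis, and the substituent on C4 next to an ortho-substituted donor carbon slows back-side attack.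
- Comparison: alternative 1 is stronger in convergence and in its intrinsic cis preference across O1. The chosen route has C3 at the right oxidation level from the start, takes its chirality from a standard auxiliary aldol, and fixes 4,5-cis by ring fusion rather than by clean inversion at a hindered benzylic carbon.

**Alternative 2:** Prins–pinacol ring contraction.
- Disconnection: C4–C5 and C2–C3, with the future formyl carbon placed between C2 and C3 in the precursor. The precursor is the 4,5-cis-1,3-dioxolane A5 bearing a Z-alkenyl group.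
- Forward key step: SnCl4 opens the acetal to the C5 oxocarbenium ion on O1, the Z-alkene attacks through C4, and C2 shifts from the carbinol carbon to C3. The ring contracts and the carbinol carbon leaves as the formyl group of A4.
- For: all four ring centres arise in one step with no sacrificial bond. Equatorial aryl groups in the chair give 2,5-cis, the Z geometry gives 4,5-cis, and C3 can relax to trans. Only aryl addition, oxidation and debenzylation would remain.
- Against: stoichiometric SnCl4 meets two benzylic ether carbons on oxygenated arenes. The cation at C3 is secondary and unstabilised, so the reaction is likely to run through a 2-oxonia-Cope/aldol sequence in which C2 becomes planar, and the enantiopurity is then at risk. The Z-alkenyl anti-diol behind A5 needs a longer preparation than an aldol adduct.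
- Comparison: alternative 2 is stronger in directness after the key step. The chosen route offers a catalytic Lewis acid, a para-alkoxybenzylic site at C6 for any positive charge, 4,5-cis from a geometric constraint instead of a conformational preference, and a four-step precursor.

**Alternative 3:** anodic (3+2) on a flavene.
- Disconnection: C3–C4 and C5–O1, after adding the O–C6 bond and a C2=C3 double bond. This leaves 1,3-diketone A7 and (S)-flav-3-ene A8.
- Forward key step: anodic oxidation mediated by ferrocene, Fe(C5H5)2, converts A7 into its C3 radical, which adds to C4 of A8 anti to the aryl group on C6. A second oxidation gives the C5 cation, and the enol oxygen closes the ring to A6.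
- For: this is the most convergent plan, with the whole skeleton and all four arenes from two pieces. The chroman ring enforces 4,5-cis as in the chosen route, and the C6 centre relays the absolute configuration and is erased at the end.
- Against: C2 and C3 are trigonal in A6. Both centres must then come from reduction of a tetrasubstituted, vinylogous-ester double bond. Syn addition gives 2,3-cis and needs a later epimerisation at C3, and the reduced β-alkoxy ketone is prone to β-elimination. A8 can lose its configuration by reversible electrocyclic opening to the ortho-quinone methide.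
- Comparison: alternative 3 is stronger in convergence and equal in how 4,5-cis is secured. It is weaker at C2 and C3, which the chosen route brings in from an aldol reaction with a predictable outcome before the key step.

Key step: step 5

Remark on the chemistry: the acetal carbon of 13 carries no descriptor because it becomes trigonal in 14; 11 is taken as a purchased compound.

## Route

Step 1
Reactants: 1 4-(benzyloxy)benzaldehyde; 2 (2-carboxyethyl)triphenylphosphonium bromide
Product: 4 (E)-4-[4-(benzyloxy)phenyl]but-3-enoic acid, via ylide carboxylate 3 (not isolated)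
Conditions: NaN(SiMe3)2 (2.4 equiv), THF, −78 °C → rt; then 1 M HCl
Reagents that add atoms: none
Why: Wittig olefination with the carboxylate-bearing ylide 3, which with aromatic aldehydes should give mainly the E β,γ-unsaturated acid; the E isomer is purified by crystallisation.

Step 2
Reactants: 4 (E)-4-[4-(benzyloxy)phenyl]but-3-enoic acid; 5 (S)-4-benzyl-1,3-oxazolidin-2-one
Product: 7 (S)-4-benzyl-3-{(E)-4-[4-(benzyloxy)phenyl]but-3-enoyl}-1,3-oxazolidin-2-one, via mixed pivalic anhydride 6 (not isolated)
Conditions: t-BuCOCl, Et3N, THF, −20 °C; then LiCl, 5, −20 °C → rt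
Reagents that add atoms: none
Why: N-acylation of the oxazolidinone through the mixed anhydride with LiCl activation; the mild amine base should leave the double bond in its aryl-conjugated β,γ position.

Step 3
Reactants: 7 (S)-4-benzyl-3-{(E)-4-[4-(benzyloxy)phenyl]but-3-enoyl}-1,3-oxazolidin-2-one; 1 4-(benzyloxy)benzaldehyde
Product: 9 (S)-4-benzyl-3-[(2S,3S)-3-[4-(benzyloxy)phenyl]-2-{(E)-2-[4-(benzyloxy)phenyl]ethenyl}-3-hydroxypropanoyl]-1,3-oxazolidin-2-one, via boron Z-dienolate 8 (not isolated)
Conditions: Bu2BOTf, i-Pr2NEt, CH2Cl2, −78 → 0 °C; then 1, −78 → 0 °C; pH 7 buffer, MeOH, 30% H2O2, 0 °C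
Reagents that add atoms: none
Why: Evans boron aldol reaction; the Z-dienolate 8 reacts at its α-carbon through a chair Zimmerman–Traxler transition state on the face away from the benzyl group of the dipole-opposed auxiliary, which sets the α-carbon (future C3, S) and the carbinol carbon (future C2, S) as the syn pair and leaves the E-styrene in place.

Step 4
Reactants: 9 (S)-4-benzyl-3-[(2S,3S)-3-[4-(benzyloxy)phenyl]-2-{(E)-2-[4-(benzyloxy)phenyl]ethenyl}-3-hydroxypropanoyl]-1,3-oxazolidin-2-one
Product: 10 (2S,3S)-3-[4-(benzyloxy)phenyl]-2-{(E)-2-[4-(benzyloxy)phenyl]ethenyl}-3-hydroxy-N-methoxy-N-methylpropanamide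
Conditions: MeONHMe·HCl, AlMe3, CH2Cl2, −20 → 0 °C; aq. potassium sodium tartrate
Reagents that add atoms: N,O-dimethylhydroxylamine hydrochloride, `CNOC.Cl`
Why: Weinreb transamidation with the aluminium amide; the free β-hydroxyl binds aluminium and directs attack to the exocyclic carbonyl group, so the auxiliary should be released without retro-aldol cleavage or epimerisation.

Step 5
Reactants: 10 (2S,3S)-3-[4-(benzyloxy)phenyl]-2-{(E)-2-[4-(benzyloxy)phenyl]ethenyl}-3-hydroxy-N-methoxy-N-methylpropanamide; 11 4-(benzyloxy)-2-hydroxybenzaldehyde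
Product: 15 (2S,3S,3aS,4S,9bR)-7-(benzyloxy)-2,4-bis[4-(benzyloxy)phenyl]-N-methoxy-N-methyl-2,3,3a,9b-tetrahydro-4H-furo[3,2-c]chromene-3-carboxamide, via dimethyl acetal 12 (not isolated), via mixed acetal 13 (not isolated), via alkoxy ortho-quinone methide 14 (not isolated)
Conditions: Sc(OTf)3 (10 mol%), HC(OMe)3 (2 equiv), CH2Cl2, 0 °C → rt
Reagents that add atoms: none
Why: Sc(OTf)3 and the orthoester convert 11 into acetal 12, which exchanges one methoxy group for the hydroxyl of 10 (13) and loses methanol to give the E-alkoxy ortho-quinone methide 14, the neutral form of the C5=O1 oxocarbenium ion. The tethered E-styrene then adds across the O=C–C=C5 unit in an intramolecular inverse-demand hetero-Diels–Alder reaction (C4 to C5, C6 to the phenol oxygen), which may equally run as a Prins attack followed by capture of the 4-benzyloxybenzyl cation; the closest known reaction type is the Sc(OTf)3/orthoformate condensation of salicylaldehydes with homoallylic alcohols to cis-fused furo[3,2-c]chromans. The oxolane closes by C4–C5 bond formation as a five-membered closure in which the styrene double bond stays exocyclic (5-exo on the alkene, with the oxocarbenium unit inside the ring), and the chroman closes by six-membered O–C6 bond formation from the phenol oxygen. C5 is set relative to C4 by the ring fusion, because the three-atom tether reaches only a cis-fused transition state, and C6 is set relative to C4 by the E geometry of the styrene (suprafacial addition, 3a-H and 4-H trans) and is erased in step 9. The sense of C4 and C5 relative to the existing centres comes from the envelope in which the aryl group on C2 and the amide on C3 lie pseudo-equatorial, so that the styrene adds on the face that places C6 anti to the amide, giving 3,4-trans and 2,5-cis. The step needs acetal exchange and cycloaddition to outrun ionisation of the C2–O bond and a 2-oxonia-Cope shift; the electron-withdrawing amide on C3 and the strongly stabilised benzylic position C6 should favour the wanted path.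

Step 6
Reactants: 16 4-bromobenzene-1,3-diol (4-bromoresorcinol)
Product: 17 2,4-bis(benzyloxy)-1-bromobenzene
Conditions: BnBr, K2CO3, DMF, rt → 50 °C
Reagents that add atoms: benzyl bromide, `BrCc1ccccc1`
Why: Williamson ether synthesis on both phenols.

Step 7
Reactants: 15 (2S,3S,3aS,4S,9bR)-7-(benzyloxy)-2,4-bis[4-(benzyloxy)phenyl]-N-methoxy-N-methyl-2,3,3a,9b-tetrahydro-4H-furo[3,2-c]chromene-3-carboxamide; 17 2,4-bis(benzyloxy)-1-bromobenzene
Product: 19 [2,4-bis(benzyloxy)phenyl][(2S,3S,3aS,4S,9bR)-7-(benzyloxy)-2,4-bis[4-(benzyloxy)phenyl]-2,3,3a,9b-tetrahydro-4H-furo[3,2-c]chromen-3-yl]methanone, via aryllithium 18 (not isolated)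
Conditions: 17, n-BuLi, THF, −78 °C; then 15, −78 → −40 °C; aq. NH4Cl
Reagents that add atoms: none
Why: bromine–lithium exchange followed by addition to the Weinreb amide; the chelated tetrahedral adduct persists until the quench, so one aryl group adds, and C3 keeps its more stable arrangement trans to both neighbours.

Step 8
Reactants: 19 [2,4-bis(benzyloxy)phenyl][(2S,3S,3aS,4S,9bR)-7-(benzyloxy)-2,4-bis[4-(benzyloxy)phenyl]-2,3,3a,9b-tetrahydro-4H-furo[3,2-c]chromen-3-yl]methanone
Product: 20 (2,4-dihydroxyphenyl)[(2S,3S,3aS,4S,9bR)-7-hydroxy-2,4-bis(4-hydroxyphenyl)-2,3,3a,9b-tetrahydro-4H-furo[3,2-c]chromen-3-yl]methanone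
Conditions: H2 (1 atm), 10% Pd/C, EtOAc–MeOH, rt, stopped after uptake of five equivalents
Reagents that add atoms: none
Why: hydrogenolysis of five aryl benzyl ethers; in neutral solvent these should be cleaved well before the cyclic benzylic C–O bonds of the oxolane and chroman or the electron-rich aryl ketone, as in debenzylations of flavans and 2,5-diaryloxolanes.

Step 9
Reactants: 20 (2,4-dihydroxyphenyl)[(2S,3S,3aS,4S,9bR)-7-hydroxy-2,4-bis(4-hydroxyphenyl)-2,3,3a,9b-tetrahydro-4H-furo[3,2-c]chromen-3-yl]methanone
Product: 22 (2,4-dihydroxyphenyl)[(2S,3S,4S,5R)-5-(2,4-dihydroxyphenyl)-4-(4-hydroxybenzyl)-2-(4-hydroxyphenyl)oxolan-3-yl]methanone, via para-quinone methide 21 (not isolated)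
Conditions: NaBH4, 0.1 M aq. NaOH–THF, argon, 0 °C → rt; then dilute HCl to pH 5
Reagents that add atoms: none
Why: in base the 4-hydroxyphenyl group on C6 expels the resorcinol oxygen as a phenoxide to give para-quinone methide 21, which takes up hydride at C6 (1,6-reduction); this is the alkaline borohydride cleavage of phenolic benzyl aryl ethers. The oxolane C–O bonds would need an alkoxide leaving group and the ketone is deactivated as its vinylogous phenoxide, so both should persist, and no stereocentre of 22 is touched.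

## Compound list

1 | 4-(benzyloxy)benzaldehyde | `O=Cc1ccc(OCc2ccccc2)cc1` | starting material
2 | (2-carboxyethyl)triphenylphosphonium bromide | `OC(=O)CC[P+](c1ccccc1)(c1ccccc1)c1ccccc1.[Br-]` | starting material
3 | sodium 3-(triphenylphosphoranylidene)propanoate (ylide carboxylate) | `[Na+].[O-]C(=O)CC=P(c1ccccc1)(c1ccccc1)c1ccccc1` | intermediate
4 | (E)-4-[4-(benzyloxy)phenyl]but-3-enoic acid | `OC(=O)C/C=C/c1ccc(OCc2ccccc2)cc1` | intermediate
5 | (S)-4-benzyl-1,3-oxazolidin-2-one | `O=C1N[C@@H](Cc2ccccc2)CO1` | starting material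
6 | (E)-4-[4-(benzyloxy)phenyl]but-3-enoic pivalic anhydride | `CC(C)(C)C(=O)OC(=O)C/C=C/c1ccc(OCc2ccccc2)cc1` | intermediate
7 | (S)-4-benzyl-3-{(E)-4-[4-(benzyloxy)phenyl]but-3-enoyl}-1,3-oxazolidin-2-one | `O=C1N(C(=O)C/C=C/c2ccc(OCc3ccccc3)cc2)[C@@H](Cc2ccccc2)CO1` | intermediate
8 | dibutylboron (1Z,3E)-dienolate of 7 | `CCCCB(CCCC)O/C(=C\C=C\c1ccc(OCc2ccccc2)cc1)N1[C@@H](Cc2ccccc2)COC1=O` | intermediate
9 | (S)-4-benzyl-3-[(2S,3S)-3-[4-(benzyloxy)phenyl]-2-{(E)-2-[4-(benzyloxy)phenyl]ethenyl}-3-hydroxypropanoyl]-1,3-oxazolidin-2-one | `O=C1N(C(=O)[C@@H](/C=C/c2ccc(OCc3ccccc3)cc2)[C@H](O)c2ccc(OCc3ccccc3)cc2)[C@@H](Cc2ccccc2)CO1` | intermediate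
10 | (2S,3S)-3-[4-(benzyloxy)phenyl]-2-{(E)-2-[4-(benzyloxy)phenyl]ethenyl}-3-hydroxy-N-methoxy-N-methylpropanamide | `CON(C)C(=O)[C@@H](/C=C/c1ccc(OCc2ccccc2)cc1)[C@H](O)c1ccc(OCc2ccccc2)cc1` | intermediate
11 | 4-(benzyloxy)-2-hydroxybenzaldehyde | `O=Cc1ccc(OCc2ccccc2)cc1O` | starting material
12 | 5-(benzyloxy)-2-(dimethoxymethyl)phenol | `COC(OC)c1ccc(OCc2ccccc2)cc1O` | intermediate
13 | (2S,3S)-3-{[4-(benzyloxy)-2-hydroxyphenyl](methoxy)methoxy}-3-[4-(benzyloxy)phenyl]-2-{(E)-2-[4-(benzyloxy)phenyl]ethenyl}-N-methoxy-N-methylpropanamide, either configuration at the acetal carbon | `CON(C)C(=O)[C@@H](/C=C/c1ccc(OCc2ccccc2)cc1)[C@H](OC(OC)c1ccc(OCc2ccccc2)cc1O)c1ccc(OCc2ccccc2)cc1` | intermediate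
14 | (2S,3S)-3-{(E)-[4-(benzyloxy)-6-oxocyclohexa-2,4-dien-1-ylidene]methoxy}-3-[4-(benzyloxy)phenyl]-2-{(E)-2-[4-(benzyloxy)phenyl]ethenyl}-N-methoxy-N-methylpropanamide | `CON(C)C(=O)[C@@H](/C=C/c1ccc(OCc2ccccc2)cc1)[C@H](O/C=C1\C=CC(OCc2ccccc2)=CC1=O)c1ccc(OCc2ccccc2)cc1` | intermediate
15 | (2S,3S,3aS,4S,9bR)-7-(benzyloxy)-2,4-bis[4-(benzyloxy)phenyl]-N-methoxy-N-methyl-2,3,3a,9b-tetrahydro-4H-furo[3,2-c]chromene-3-carboxamide | `CON(C)C(=O)[C@H]1[C@@H]2[C@@H](c3ccc(OCc4ccccc4)cc3)Oc3cc(OCc4ccccc4)ccc3[C@@H]2O[C@@H]1c1ccc(OCc2ccccc2)cc1` | intermediate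
16 | 4-bromobenzene-1,3-diol | `Oc1ccc(Br)c(O)c1` | starting material
17 | 2,4-bis(benzyloxy)-1-bromobenzene | `Brc1ccc(OCc2ccccc2)cc1OCc1ccccc1` | intermediate
18 | [2,4-bis(benzyloxy)phenyl]lithium | `[Li]c1ccc(OCc2ccccc2)cc1OCc1ccccc1` | intermediate
19 | [2,4-bis(benzyloxy)phenyl][(2S,3S,3aS,4S,9bR)-7-(benzyloxy)-2,4-bis[4-(benzyloxy)phenyl]-2,3,3a,9b-tetrahydro-4H-furo[3,2-c]chromen-3-yl]methanone | `O=C(c1ccc(OCc2ccccc2)cc1OCc1ccccc1)[C@H]1[C@@H]2[C@@H](c3ccc(OCc4ccccc4)cc3)Oc3cc(OCc4ccccc4)ccc3[C@@H]2O[C@@H]1c1ccc(OCc2ccccc2)cc1` | intermediate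
20 | (2,4-dihydroxyphenyl)[(2S,3S,3aS,4S,9bR)-7-hydroxy-2,4-bis(4-hydroxyphenyl)-2,3,3a,9b-tetrahydro-4H-furo[3,2-c]chromen-3-yl]methanone | `O=C(c1ccc(O)cc1O)[C@H]1[C@@H]2[C@@H](c3ccc(O)cc3)Oc3cc(O)ccc3[C@@H]2O[C@@H]1c1ccc(O)cc1` | intermediate
21 | (2,4-dihydroxyphenyl)[(2S,3S,4S,5R)-5-(2,4-dihydroxyphenyl)-2-(4-hydroxyphenyl)-4-[(4-oxocyclohexa-2,5-dien-1-ylidene)methyl]oxolan-3-yl]methanone | `O=C(c1ccc(O)cc1O)[C@H]1[C@H](C=C2C=CC(=O)C=C2)[C@H](c2ccc(O)cc2O)O[C@@H]1c1ccc(O)cc1` | intermediate
22 | (2,4-dihydroxyphenyl)[(2S,3S,4S,5R)-5-(2,4-dihydroxyphenyl)-4-(4-hydroxybenzyl)-2-(4-hydroxyphenyl)oxolan-3-yl]methanone | `O=C(c1ccc(O)cc1O)[C@H]1[C@H](Cc2ccc(O)cc2)[C@H](c2ccc(O)cc2O)O[C@@H]1c1ccc(O)cc1` | target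

## Step count and least certain steps

Total: 9 steps. Longest linear sequence: 8 steps (steps 1–5 and 7–9, from 1 and 2); step 6 is a one-step side branch.

**Step 5 (key step).**
- Risk: the hindered secondary alcohol 10 may exchange into the acetal slowly. The Lewis acid could then ionise the benzylic C2–O bond first, with elimination, methanolysis or retro-aldol cleavage, or a 2-oxonia-Cope shift could exchange the aldehyde partners. Facial selectivity on the styrene may also be incomplete, which would give the 3,4-cis/2,5-trans isomer.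
- Fallback: the dehydrative condensation is replaced by a silyl-transfer coupling of two pre-formed partners at low temperature. It sets out from 10 and 11 and comes back at 15. Alcohol 10 is silylated (Me3SiCl, imidazole, CH2Cl2) to (2S,3S)-3-[4-(benzyloxy)phenyl]-2-{(E)-2-[4-(benzyloxy)phenyl]ethenyl}-N-methoxy-N-methyl-3-[(trimethylsilyl)oxy]propanamide F1. Aldehyde 11 is converted separately into acetal 12 (HC(OMe)3, catalytic pyridinium p-toluenesulfonate, MeOH) and used crude. The two are combined with Me3SiOTf and 2,6-di-tert-butylpyridine in CH2Cl2 at −78 °C. Transfer of the silyl group to a methoxy group forms the mixed acetal and then 14 without free alcohol or water, and the cycloaddition gives 15.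

**Step 9.**
- Risk: hydride reduction of the aryl ketone, or enolisation at C3 with β-elimination of O1, may compete with quinone methide formation if the opening is slow. Prolonged exposure could also open the oxolane ether bonds through their own quinone methides.
- Fallback: the chroman is opened while C3 still carries the amide, which borohydride does not reduce and which enolises far less readily. The fallback sets out from 15 and comes back at 22. Hydrogenolysis of 15 (H2, 10% Pd/C) gives (2S,3S,3aS,4S,9bR)-7-hydroxy-2,4-bis(4-hydroxyphenyl)-N-methoxy-N-methyl-2,3,3a,9b-tetrahydro-4H-furo[3,2-c]chromene-3-carboxamide F2. NaBH4 in dilute aqueous NaOH opens it through the para-quinone methide amide F3 (not isolated) to (2S,3S,4S,5R)-5-(2,4-dihydroxyphenyl)-4-(4-hydroxybenzyl)-2-(4-hydroxyphenyl)-N-methoxy-N-methyloxolane-3-carboxamide F4. Benzylation (BnBr, K2CO3, DMF) gives the tetrabenzyl ether F5. Addition of 18, made as in step 7, gives the hexabenzyl ketone F6, and hydrogenolysis of F6 gives 22.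

**Step 7.**
- Risk: the two substituents flanking C3 slow addition to the amide, so the aryllithium may act as a base at C3–H. The resulting amide enolate can expel O1 and open the oxolane.
- Fallback: the aryl group is added to an aldehyde, which reacts far faster than it enolises. The fallback sets out from 15 and comes back at 19. Reduction with i-Bu2AlH (THF, −78 °C) gives (2S,3S,3aS,4S,9bR)-7-(benzyloxy)-2,4-bis[4-(benzyloxy)phenyl]-2,3,3a,9b-tetrahydro-4H-furo[3,2-c]chromene-3-carbaldehyde F7. Addition of 18 at −78 °C gives the secondary alcohol F8 as a mixture of epimers at the new carbinol carbon. Oxidation with Dess–Martin periodinane (CH2Cl2, NaHCO3) gives 19.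

**Step 3.**
- Risk: the aryl-conjugated dienolate may form incompletely or react with less α- and face-selectivity than a simple enolate. The electron-rich adduct may suffer retro-aldol cleavage or migration of the double bond into conjugation during work-up.
- Fallback: the aldol is run on the parent crotonyl system and the arene is attached afterwards. The fallback sets out from 5 and 1 and comes back at 9. Auxiliary 5 is acylated with (E)-but-2-enoyl chloride (Et3N, LiCl, THF) to (S)-4-benzyl-3-[(E)-but-2-enoyl]-1,3-oxazolidin-2-one F9. Bu2BOTf and i-Pr2NEt remove a γ-proton to give the boron dienolate F10 (not isolated), which adds 1 at its α-carbon to give (S)-4-benzyl-3-[(2S)-2-{(S)-[4-(benzyloxy)phenyl](hydroxy)methyl}but-3-enoyl]-1,3-oxazolidin-2-one F11. Cross-metathesis of F11 with purchased 1-(benzyloxy)-4-ethenylbenzene F12 (second-generation Hoveyda–Grubbs catalyst, CH2Cl2, 40 °C) installs the E-styrene and gives 9.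

## Further compounds

F1 | step 5 | (2S,3S)-3-[4-(benzyloxy)phenyl]-2-{(E)-2-[4-(benzyloxy)phenyl]ethenyl}-N-methoxy-N-methyl-3-[(trimethylsilyl)oxy]propanamide | `CON(C)C(=O)[C@@H](/C=C/c1ccc(OCc2ccccc2)cc1)[C@H](O[Si](C)(C)C)c1ccc(OCc2ccccc2)cc1`
F2 | step 9 | (2S,3S,3aS,4S,9bR)-7-hydroxy-2,4-bis(4-hydroxyphenyl)-N-methoxy-N-methyl-2,3,3a,9b-tetrahydro-4H-furo[3,2-c]chromene-3-carboxamide | `CON(C)C(=O)[C@H]1[C@@H]2[C@@H](c3ccc(O)cc3)Oc3cc(O)ccc3[C@@H]2O[C@@H]1c1ccc(O)cc1`
F3 | step 9 | (2S,3S,4S,5R)-5-(2,4-dihydroxyphenyl)-2-(4-hydroxyphenyl)-N-methoxy-N-methyl-4-[(4-oxocyclohexa-2,5-dien-1-ylidene)methyl]oxolane-3-carboxamide (not isolated) | `CON(C)C(=O)[C@H]1[C@H](C=C2C=CC(=O)C=C2)[C@H](c2ccc(O)cc2O)O[C@@H]1c1ccc(O)cc1`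
F4 | step 9 | (2S,3S,4S,5R)-5-(2,4-dihydroxyphenyl)-4-(4-hydroxybenzyl)-2-(4-hydroxyphenyl)-N-methoxy-N-methyloxolane-3-carboxamide | `CON(C)C(=O)[C@H]1[C@H](Cc2ccc(O)cc2)[C@H](c2ccc(O)cc2O)O[C@@H]1c1ccc(O)cc1`
F5 | step 9 | (2S,3S,4S,5R)-4-[4-(benzyloxy)benzyl]-5-[2,4-bis(benzyloxy)phenyl]-2-[4-(benzyloxy)phenyl]-N-methoxy-N-methyloxolane-3-carboxamide | `CON(C)C(=O)[C@H]1[C@H](Cc2ccc(OCc3ccccc3)cc2)[C@H](c2ccc(OCc3ccccc3)cc2OCc2ccccc2)O[C@@H]1c1ccc(OCc2ccccc2)cc1`
F6 | step 9 | [2,4-bis(benzyloxy)phenyl]{(2S,3S,4S,5R)-4-[4-(benzyloxy)benzyl]-5-[2,4-bis(benzyloxy)phenyl]-2-[4-(benzyloxy)phenyl]oxolan-3-yl}methanone | `O=C(c1ccc(OCc2ccccc2)cc1OCc1ccccc1)[C@H]1[C@H](Cc2ccc(OCc3ccccc3)cc2)[C@H](c2ccc(OCc3ccccc3)cc2OCc2ccccc2)O[C@@H]1c1ccc(OCc2ccccc2)cc1`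
F7 | step 7 | (2S,3S,3aS,4S,9bR)-7-(benzyloxy)-2,4-bis[4-(benzyloxy)phenyl]-2,3,3a,9b-tetrahydro-4H-furo[3,2-c]chromene-3-carbaldehyde | `O=C[C@H]1[C@@H]2[C@@H](c3ccc(OCc4ccccc4)cc3)Oc3cc(OCc4ccccc4)ccc3[C@@H]2O[C@@H]1c1ccc(OCc2ccccc2)cc1`
F8 | step 7 | [2,4-bis(benzyloxy)phenyl][(2S,3R,3aS,4S,9bR)-7-(benzyloxy)-2,4-bis[4-(benzyloxy)phenyl]-2,3,3a,9b-tetrahydro-4H-furo[3,2-c]chromen-3-yl]methanol, both epimers at the carbinol carbon | `OC(c1ccc(OCc2ccccc2)cc1OCc1ccccc1)[C@H]1[C@@H]2[C@@H](c3ccc(OCc4ccccc4)cc3)Oc3cc(OCc4ccccc4)ccc3[C@@H]2O[C@@H]1c1ccc(OCc2ccccc2)cc1`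
F9 | step 3 | (S)-4-benzyl-3-[(E)-but-2-enoyl]-1,3-oxazolidin-2-one | `O=C1N(C(=O)/C=C/C)[C@@H](Cc2ccccc2)CO1`
F10 | step 3 | dibutylboron (Z)-dienolate of F9 (not isolated) | `CCCCB(CCCC)O/C(=C\C=C)N1[C@@H](Cc2ccccc2)COC1=O`
F11 | step 3 | (S)-4-benzyl-3-[(2S)-2-{(S)-[4-(benzyloxy)phenyl](hydroxy)methyl}but-3-enoyl]-1,3-oxazolidin-2-one | `O=C1N(C(=O)[C@@H](C=C)[C@H](O)c2ccc(OCc3ccccc3)cc2)[C@@H](Cc2ccccc2)CO1`
F12 | step 3 | 1-(benzyloxy)-4-ethenylbenzene (purchased) | `C=Cc1ccc(OCc2ccccc2)cc1`
A1 | alternative 1 | dibenzyl 4-(4-acetoxybenzyl)-2-(4-acetoxyphenyl)-5-(2,4-diacetoxyphenyl)oxolane-3,3-dicarboxylate, C2, C4 and C5 as in 22 | `O=C(OCc1ccccc1)C1(C(=O)OCc2ccccc2)[C@H](Cc2ccc(OC(C)=O)cc2)[C@H](c2ccc(OC(C)=O)cc2OC(C)=O)O[C@@H]1c1ccc(OC(C)=O)cc1`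
A2 | alternative 1 | dibenzyl trans-2-(4-acetoxybenzyl)-3-(2,4-diacetoxyphenyl)cyclopropane-1,1-dicarboxylate, C4 as in 22 and C5 inverted | `O=C(OCc1ccccc1)C1(C(=O)OCc2ccccc2)[C@H](Cc2ccc(OC(C)=O)cc2)[C@H]1c1ccc(OC(C)=O)cc1OC(C)=O`
A3 | alternative 1 | 4-acetoxybenzaldehyde | `CC(=O)Oc1ccc(C=O)cc1`
A4 | alternative 2 | 4-[4-(benzyloxy)benzyl]-5-[2,4-bis(benzyloxy)phenyl]-2-[4-(benzyloxy)phenyl]oxolane-3-carbaldehyde, all four ring centres as in 22 | `O=C[C@H]1[C@H](Cc2ccc(OCc3ccccc3)cc2)[C@H](c2ccc(OCc3ccccc3)cc2OCc3ccccc3)O[C@@H]1c1ccc(OCc3ccccc3)cc1`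
A5 | alternative 2 | 4,5-cis-2-[2,4-bis(benzyloxy)phenyl]-4-[4-(benzyloxy)phenyl]-5-{(Z)-3-[4-(benzyloxy)phenyl]prop-1-enyl}-1,3-dioxolane, C2 of 22 as in the target, either configuration at the acetal carbon | `C1(c2ccc(OCc3ccccc3)cc2OCc2ccccc2)O[C@H](c2ccc(OCc3ccccc3)cc2)[C@H](/C=C\Cc2ccc(OCc3ccccc3)cc2)O1`
A6 | alternative 3 | cis-fused 3-[2,4-bis(benzyloxy)benzoyl]-7-(benzyloxy)-2,4-bis[4-(benzyloxy)phenyl]-3a,9b-dihydro-4H-furo[3,2-c]chromene, C4 and C5 of 22 as in the target | `O=C(c1ccc(OCc4ccccc4)cc1OCc4ccccc4)C1=C(c2ccc(OCc4ccccc4)cc2)O[C@H]2c3ccc(OCc4ccccc4)cc3O[C@H](c3ccc(OCc4ccccc4)cc3)[C@@H]12`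
A7 | alternative 3 | 1-[2,4-bis(benzyloxy)phenyl]-3-[4-(benzyloxy)phenyl]propane-1,3-dione | `O=C(CC(=O)c1ccc(OCc2ccccc2)cc1)c1ccc(OCc2ccccc2)cc1OCc1ccccc1`
A8 | alternative 3 | (S)-7-(benzyloxy)-2-[4-(benzyloxy)phenyl]-2H-chromene | `C(c1ccccc1)Oc1ccc2C=C[C@@H](c3ccc(OCc4ccccc4)cc3)Oc2c1`
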